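**Plan**

- Retrosynthesis: cut the eight O–CH3 bonds, then the stilbene C=C (Horner–Wadsworth–Emmons), then O1–C7a and C2–C3 of dihydrobenzofuran A (the ring system that carries the stilbene), then the aryl–CH2 bond that joins the two halves (Negishi coupling), then the same pair O1–C7a and C2–C3 in dihydrobenzofuran B.
- Enabling feature: in both ring systems O1–C2 is the C=O of an aryl aldehyde, C3 is a doubly benzylic CH, and C7a is the benzo-ring carbon ortho to C3a. Both benzo rings carry the same 4-oxygen/6-carbon pattern, so one iodo sulfoxide (6) serves twice.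
- Helper: an (R)-p-tolylsulfinyl group on the future C7a directs the ortho-lithiation that installs the iodine used for benzylation, chelates the benzylic lithium, steers the face of its addition to the aldehyde, and is then expelled as sulfenate by the alkoxide, so it is gone once the ring is closed.
- Forward order: sulfinylarene 4; ortho-iodide 6; Negishi benzylation; addition–ring closure to dihydrobenzofuran B; CH2Br and its benzylzinc; Negishi coupling with a second portion of 6; addition–ring closure to dihydrobenzofuran A; stilbene; demethylation.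
- Stereochemistry: C3 of each ring from the sulfur centre (1,4-induction through the C–Li···O=S chelate); C2 of each ring trans to C3 by the preference of the addition and by acid equilibration through the alkoxybenzylic cation at C2.

Key step: step 10

Assumption: the sense of 1,4-induction is taken from the chelate model in which the p-tolyl group lies on the face away from the lithium and the aldehyde enters on the lithium face, so that the (R)-sulfoxide should give (3R); should the opposite sense be found, (1R,2S,5R)-menthyl (S)-p-toluenesulfinate is used in step 2 and nothing else changes.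

**Step 1**
Reactants: 1 3-bromo-5-methoxybenzaldehyde
Product: 2 2-(3-bromo-5-methoxyphenyl)-1,3-dioxolane
Conditions: ethylene glycol, p-TsOH (cat.), toluene, reflux, Dean–Stark trap
Reagents that add atoms: ethylene glycol, OCCO
Why: Acid-catalysed acetalisation with azeotropic removal of water masks the aldehyde against the organometallic steps that follow.

**Step 2**
Reactants: 2 2-(3-bromo-5-methoxyphenyl)-1,3-dioxolane
Product: 4 2-{3-methoxy-5-[(R)-p-tolylsulfinyl]phenyl}-1,3-dioxolane, via arylmagnesium bromide 3 (not isolated)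
Conditions: Mg, THF, reflux; then (1S,2R,5S)-menthyl (R)-p-toluenesulfinate, toluene, 0 °C
Reagents that add atoms: (1S,2R,5S)-menthyl (R)-p-toluenesulfinate, CC(C)[C@H]1CC[C@H](C)C[C@@H]1O[S@@](=O)c1ccc(C)cc1
Why: Andersen sulfoxide synthesis, in which the aryl Grignard reagent displaces mentholate with inversion at sulfur and so sets the (R)-sulfinyl centre.

**Step 3**
Reactants: 4 2-{3-methoxy-5-[(R)-p-tolylsulfinyl]phenyl}-1,3-dioxolane
Product: 6 2-{4-iodo-3-methoxy-5-[(R)-p-tolylsulfinyl]phenyl}-1,3-dioxolane, via aryllithium 5 (not isolated)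
Conditions: LiN(iPr)2 (1.1 equiv), THF, −78 °C; then I2, −78 → 0 °C
Reagents that add atoms: iodine, II
Why: Directed ortho-metalation with the non-nucleophilic amide base should occur at the CH flanked by the sulfinyl and methoxy groups, and iodine traps the aryllithium without touching the sulfur centre.

**Step 4**
Reactants: 6 2-{4-iodo-3-methoxy-5-[(R)-p-tolylsulfinyl]phenyl}-1,3-dioxolane; 7 3,5-dimethoxybenzyl bromide
Product: 9 2-{4-(3,5-dimethoxybenzyl)-3-methoxy-5-[(R)-p-tolylsulfinyl]phenyl}-1,3-dioxolane, via benzylzinc bromide 8 (not isolated)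
Conditions: 7, Zn dust (activated with BrCH2CH2Br and Me3SiCl), THF, 0 °C; then 6, Pd(OAc)2 (2 mol %), SPhos (4 mol %), 25 → 50 °C
Reagents that add atoms: none
Why: Zinc inserts into the benzylic C–Br bond, and the non-basic benzylzinc bromide should couple with the hindered aryl iodide in a Negishi cross-coupling that leaves the sulfoxide and the acidic diarylmethane product untouched.

**Step 5**
Reactants: 9 2-{4-(3,5-dimethoxybenzyl)-3-methoxy-5-[(R)-p-tolylsulfinyl]phenyl}-1,3-dioxolane; 10 2,4-dimethoxybenzaldehyde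
Product: 13 2-[(2R,3R)-2-(2,4-dimethoxyphenyl)-3-(3,5-dimethoxyphenyl)-4-methoxy-2,3-dihydrobenzofuran-6-yl]-1,3-dioxolane, via benzyllithium 11 (not isolated), via lithium alkoxide 12 (not isolated)
Conditions: LiN(iPr)2 (1.1 equiv), THF, −78 °C; 10; then DMPU, −78 → 55 °C
Reagents that add atoms: none
Why: Proposed new method: the sulfinyl-chelated benzyllithium should add to the aldehyde on the face away from the p-tolyl group (1,4-induction sets C3) and the alkoxide should then displace p-toluenesulfenate at the ipso carbon in a 5-exo addition–elimination, the closest known reaction types being the tandem addition–cyclisation of 2-sulfinylbenzyl carbanions with imines that gives indolines with loss of the sulfinyl group and the base-promoted substitution of aryl sulfoxides by alkoxides.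

**Step 6**
Reactants: 13 2-[(2R,3R)-2-(2,4-dimethoxyphenyl)-3-(3,5-dimethoxyphenyl)-4-methoxy-2,3-dihydrobenzofuran-6-yl]-1,3-dioxolane
Product: 14 (2R,3R)-2-(2,4-dimethoxyphenyl)-3-(3,5-dimethoxyphenyl)-4-methoxy-2,3-dihydrobenzofuran-6-carbaldehyde
Conditions: CF3CO2H, H2O, CH2Cl2, 0 °C
Reagents that add atoms: water, O
Why: Aqueous acid hydrolyses the dioxolane, and reversible ionisation of the O1–C2 bond to the 2,4-dimethoxybenzylic cation should let any cis isomer settle into the more stable 2,3-trans ring while C3 stays untouched.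

**Step 7**
Reactants: 14 (2R,3R)-2-(2,4-dimethoxyphenyl)-3-(3,5-dimethoxyphenyl)-4-methoxy-2,3-dihydrobenzofuran-6-carbaldehyde
Product: 15 [(2R,3R)-2-(2,4-dimethoxyphenyl)-3-(3,5-dimethoxyphenyl)-4-methoxy-2,3-dihydrobenzofuran-6-yl]methanol
Conditions: NaBH4, MeOH–THF, 0 °C
Reagents that add atoms: none
Why: Borohydride reduction of an aryl aldehyde is chemoselective and touches no stereocentre.

**Step 8**
Reactants: 15 [(2R,3R)-2-(2,4-dimethoxyphenyl)-3-(3,5-dimethoxyphenyl)-4-methoxy-2,3-dihydrobenzofuran-6-yl]methanol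
Product: 16 (2R,3R)-6-(bromomethyl)-2-(2,4-dimethoxyphenyl)-3-(3,5-dimethoxyphenyl)-4-methoxy-2,3-dihydrobenzofuran
Conditions: CBr4, PPh3, CH2Cl2, 0 °C
Reagents that add atoms: carbon tetrabromide, BrC(Br)(Br)Br
Why: The Appel reaction converts the benzylic alcohol into the bromide under neutral conditions that leave the acid-sensitive ring alone.

**Step 9**
Reactants: 16 (2R,3R)-6-(bromomethyl)-2-(2,4-dimethoxyphenyl)-3-(3,5-dimethoxyphenyl)-4-methoxy-2,3-dihydrobenzofuran; 6 2-{4-iodo-3-methoxy-5-[(R)-p-tolylsulfinyl]phenyl}-1,3-dioxolane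
Product: 18 2-{4-{[(2R,3R)-2-(2,4-dimethoxyphenyl)-3-(3,5-dimethoxyphenyl)-4-methoxy-2,3-dihydrobenzofuran-6-yl]methyl}-3-methoxy-5-[(R)-p-tolylsulfinyl]phenyl}-1,3-dioxolane, via benzofuranylmethylzinc bromide 17 (not isolated)
Conditions: 16, Zn dust (activated with BrCH2CH2Br and Me3SiCl), THF, 0 °C; then 6, Pd(OAc)2 (2 mol %), SPhos (4 mol %), 25 → 50 °C
Reagents that add atoms: none
Why: The same zinc insertion and Negishi cross-coupling as in step 4 joins the benzofuranylmethyl unit to a second portion of iodide 6, the neutral organozinc leaving the C2 and C3 stereocentres of 16 alone.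

**Step 10**
Reactants: 18 2-{4-{[(2R,3R)-2-(2,4-dimethoxyphenyl)-3-(3,5-dimethoxyphenyl)-4-methoxy-2,3-dihydrobenzofuran-6-yl]methyl}-3-methoxy-5-[(R)-p-tolylsulfinyl]phenyl}-1,3-dioxolane; 19 4-methoxybenzaldehyde
Product: 22 2-{(2R,3R)-3-[(2R,3R)-2-(2,4-dimethoxyphenyl)-3-(3,5-dimethoxyphenyl)-4-methoxy-2,3-dihydrobenzofuran-6-yl]-4-methoxy-2-(4-methoxyphenyl)-2,3-dihydrobenzofuran-6-yl}-1,3-dioxolane, via benzyllithium 20 (not isolated), via lithium alkoxide 21 (not isolated)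
Conditions: LiN(iPr)2 (1.05 equiv), THF, −78 °C; 19; then DMPU, −78 → 55 °C
Reagents that add atoms: none
Why: Proposed new method: LiN(iPr)2 should remove a proton from the CH2 between ring A and the benzofuranyl ring, the lithium being held by the sulfinyl oxygen; this benzyllithium adds to the aldehyde carbon (bond C3–C2), and on warming the lithium alkoxide attacks C7a ipso to sulfur and expels p-toluenesulfenate (bond O1–C7a). The closest known reaction types are the tandem addition–cyclisation of 2-(p-tolylsulfinyl)benzyl carbanions with imines, which gives indolines by displacement of the sulfinyl group, and the base-promoted substitution of aryl sulfoxides by alkoxides. The dihydrofuran ring closes by a 5-exo-trig addition–elimination at C7a. C3 is controlled by the (R)-sulfinyl group through the six-membered C–Li···O=S chelate, the aldehyde entering on the lithium face away from the p-tolyl group; C2 is controlled by the preference of the two aryl groups for a trans arrangement in the addition and ring closure, and any cis isomer is corrected in step 11. The step needs deprotonation at the ring A CH2 and not at C3–H of the existing dihydrobenzofuran, which the sulfinyl-directed lithiation at −78 °C with one equivalent of base should secure, and attack of the alkoxide at carbon and not at sulfur, which the five-membered transition state favours.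

**Step 11**
Reactants: 22 2-{(2R,3R)-3-[(2R,3R)-2-(2,4-dimethoxyphenyl)-3-(3,5-dimethoxyphenyl)-4-methoxy-2,3-dihydrobenzofuran-6-yl]-4-methoxy-2-(4-methoxyphenyl)-2,3-dihydrobenzofuran-6-yl}-1,3-dioxolane
Product: 23 (2R,3R)-3-[(2R,3R)-2-(2,4-dimethoxyphenyl)-3-(3,5-dimethoxyphenyl)-4-methoxy-2,3-dihydrobenzofuran-6-yl]-4-methoxy-2-(4-methoxyphenyl)-2,3-dihydrobenzofuran-6-carbaldehyde
Conditions: CF3CO2H, H2O, CH2Cl2, 0 °C
Reagents that add atoms: water, O
Why: Acetal hydrolysis, with reversible ionisation at C2 to the 4-methoxybenzylic cation that should bring any cis isomer of ring system A to the trans form without touching C3.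

**Step 12**
Reactants: 23 (2R,3R)-3-[(2R,3R)-2-(2,4-dimethoxyphenyl)-3-(3,5-dimethoxyphenyl)-4-methoxy-2,3-dihydrobenzofuran-6-yl]-4-methoxy-2-(4-methoxyphenyl)-2,3-dihydrobenzofuran-6-carbaldehyde; 24 diethyl (4-methoxybenzyl)phosphonate
Product: 26 (2R,3R)-3-[(2R,3R)-2-(2,4-dimethoxyphenyl)-3-(3,5-dimethoxyphenyl)-4-methoxy-2,3-dihydrobenzofuran-6-yl]-4-methoxy-2-(4-methoxyphenyl)-6-[(E)-4-methoxystyryl]-2,3-dihydrobenzofuran, via phosphonate carbanion 25 (not isolated)
Conditions: 24, KOtBu, THF, 0 °C; then 23, 0 °C → rt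
Reagents that add atoms: none
Why: Horner–Wadsworth–Emmons olefination of a non-enolisable aryl aldehyde with a preformed benzylphosphonate anion should give the (E)-stilbene.

**Step 13**
Reactants: 26 (2R,3R)-3-[(2R,3R)-2-(2,4-dimethoxyphenyl)-3-(3,5-dimethoxyphenyl)-4-methoxy-2,3-dihydrobenzofuran-6-yl]-4-methoxy-2-(4-methoxyphenyl)-6-[(E)-4-methoxystyryl]-2,3-dihydrobenzofuran
Product: 27 (2R,3R)-3-[(2R,3R)-2-(2,4-dihydroxyphenyl)-3-(3,5-dihydroxyphenyl)-4-hydroxy-2,3-dihydrobenzofuran-6-yl]-2-(4-hydroxyphenyl)-6-[(E)-4-hydroxystyryl]-2,3-dihydrobenzofuran-4-ol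
Conditions: BBr3, CH2Cl2, −78 → 0 °C; then H2O
Reagents that add atoms: none
Why: Boron tribromide cleaves all eight aryl methyl ethers, and the acidic medium keeps both 2-aryl centres in the stable trans arrangement.

**Compound list**

1 | 3-bromo-5-methoxybenzaldehyde | COc1cc(Br)cc(C=O)c1 | starting material
2 | 2-(3-bromo-5-methoxyphenyl)-1,3-dioxolane | COc1cc(Br)cc(c1)C1OCCO1 | intermediate
3 | [3-(1,3-dioxolan-2-yl)-5-methoxyphenyl]magnesium bromide | COc1cc([Mg]Br)cc(c1)C1OCCO1 | intermediate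
4 | 2-{3-methoxy-5-[(R)-p-tolylsulfinyl]phenyl}-1,3-dioxolane | Cc1ccc(cc1)[S@@](=O)c1cc(OC)cc(c1)C1OCCO1 | intermediate
5 | {4-(1,3-dioxolan-2-yl)-2-methoxy-6-[(R)-p-tolylsulfinyl]phenyl}lithium | Cc1ccc(cc1)[S@@](=O)c1cc(cc(OC)c1[Li])C1OCCO1 | intermediate
6 | 2-{4-iodo-3-methoxy-5-[(R)-p-tolylsulfinyl]phenyl}-1,3-dioxolane | Cc1ccc(cc1)[S@@](=O)c1cc(cc(OC)c1I)C1OCCO1 | intermediate
7 | 3,5-dimethoxybenzyl bromide | COc1cc(CBr)cc(OC)c1 | starting material
8 | (3,5-dimethoxybenzyl)zinc bromide | COc1cc(C[Zn]Br)cc(OC)c1 | intermediate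
9 | 2-{4-(3,5-dimethoxybenzyl)-3-methoxy-5-[(R)-p-tolylsulfinyl]phenyl}-1,3-dioxolane | Cc1ccc(cc1)[S@@](=O)c1cc(cc(OC)c1Cc1cc(OC)cc(OC)c1)C1OCCO1 | intermediate
10 | 2,4-dimethoxybenzaldehyde | COc1ccc(C=O)c(OC)c1 | starting material
11 | {(3,5-dimethoxyphenyl){4-(1,3-dioxolan-2-yl)-2-methoxy-6-[(R)-p-tolylsulfinyl]phenyl}methyl}lithium (configurationally labile at carbon) | Cc1ccc(cc1)[S@@](=O)c1cc(cc(OC)c1C([Li])c1cc(OC)cc(OC)c1)C1OCCO1 | intermediate
12 | lithium (1R,2R)-1-(2,4-dimethoxyphenyl)-2-(3,5-dimethoxyphenyl)-2-{4-(1,3-dioxolan-2-yl)-2-methoxy-6-[(R)-p-tolylsulfinyl]phenyl}ethanolate | [Li]O[C@@H](c1ccc(OC)cc1OC)[C@@H](c1c(OC)cc(cc1[S@](=O)c1ccc(C)cc1)C1OCCO1)c1cc(OC)cc(OC)c1 | intermediate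
13 | 2-[(2R,3R)-2-(2,4-dimethoxyphenyl)-3-(3,5-dimethoxyphenyl)-4-methoxy-2,3-dihydrobenzofuran-6-yl]-1,3-dioxolane | C1(OCCO1)c1cc(OC)c2c(c1)O[C@@H](c1ccc(OC)cc1OC)[C@@H]2c1cc(OC)cc(OC)c1 | intermediate
14 | (2R,3R)-2-(2,4-dimethoxyphenyl)-3-(3,5-dimethoxyphenyl)-4-methoxy-2,3-dihydrobenzofuran-6-carbaldehyde | O=Cc1cc(OC)c2c(c1)O[C@@H](c1ccc(OC)cc1OC)[C@@H]2c1cc(OC)cc(OC)c1 | intermediate
15 | [(2R,3R)-2-(2,4-dimethoxyphenyl)-3-(3,5-dimethoxyphenyl)-4-methoxy-2,3-dihydrobenzofuran-6-yl]methanol | OCc1cc(OC)c2c(c1)O[C@@H](c1ccc(OC)cc1OC)[C@@H]2c1cc(OC)cc(OC)c1 | intermediate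
16 | (2R,3R)-6-(bromomethyl)-2-(2,4-dimethoxyphenyl)-3-(3,5-dimethoxyphenyl)-4-methoxy-2,3-dihydrobenzofuran | BrCc1cc(OC)c2c(c1)O[C@@H](c1ccc(OC)cc1OC)[C@@H]2c1cc(OC)cc(OC)c1 | intermediate
17 | {[(2R,3R)-2-(2,4-dimethoxyphenyl)-3-(3,5-dimethoxyphenyl)-4-methoxy-2,3-dihydrobenzofuran-6-yl]methyl}zinc bromide | Br[Zn]Cc1cc(OC)c2c(c1)O[C@@H](c1ccc(OC)cc1OC)[C@@H]2c1cc(OC)cc(OC)c1 | intermediate
18 | 2-{4-{[(2R,3R)-2-(2,4-dimethoxyphenyl)-3-(3,5-dimethoxyphenyl)-4-methoxy-2,3-dihydrobenzofuran-6-yl]methyl}-3-methoxy-5-[(R)-p-tolylsulfinyl]phenyl}-1,3-dioxolane | Cc1ccc(cc1)[S@@](=O)c1cc(cc(OC)c1Cc1cc(OC)c2c(c1)O[C@@H](c1ccc(OC)cc1OC)[C@@H]2c1cc(OC)cc(OC)c1)C1OCCO1 | intermediate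
19 | 4-methoxybenzaldehyde | COc1ccc(C=O)cc1 | starting material
20 | benzylic lithium derivative of 18 (lithium on the CH between ring A and the benzofuranyl ring, configurationally labile at carbon) | Cc1ccc(cc1)[S@@](=O)c1cc(cc(OC)c1C([Li])c1cc(OC)c2c(c1)O[C@@H](c1ccc(OC)cc1OC)[C@@H]2c1cc(OC)cc(OC)c1)C1OCCO1 | intermediate
21 | lithium (1R,2R)-2-[(2R,3R)-2-(2,4-dimethoxyphenyl)-3-(3,5-dimethoxyphenyl)-4-methoxy-2,3-dihydrobenzofuran-6-yl]-2-{4-(1,3-dioxolan-2-yl)-2-methoxy-6-[(R)-p-tolylsulfinyl]phenyl}-1-(4-methoxyphenyl)ethanolate | [Li]O[C@@H](c1ccc(OC)cc1)[C@@H](c1c(OC)cc(cc1[S@](=O)c1ccc(C)cc1)C1OCCO1)c1cc(OC)c2c(c1)O[C@@H](c1ccc(OC)cc1OC)[C@@H]2c1cc(OC)cc(OC)c1 | intermediate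
22 | 2-{(2R,3R)-3-[(2R,3R)-2-(2,4-dimethoxyphenyl)-3-(3,5-dimethoxyphenyl)-4-methoxy-2,3-dihydrobenzofuran-6-yl]-4-methoxy-2-(4-methoxyphenyl)-2,3-dihydrobenzofuran-6-yl}-1,3-dioxolane | C1(OCCO1)c1cc(OC)c2c(c1)O[C@@H](c1ccc(OC)cc1)[C@@H]2c1cc(OC)c2c(c1)O[C@@H](c1ccc(OC)cc1OC)[C@@H]2c1cc(OC)cc(OC)c1 | intermediate
23 | (2R,3R)-3-[(2R,3R)-2-(2,4-dimethoxyphenyl)-3-(3,5-dimethoxyphenyl)-4-methoxy-2,3-dihydrobenzofuran-6-yl]-4-methoxy-2-(4-methoxyphenyl)-2,3-dihydrobenzofuran-6-carbaldehyde | O=Cc1cc(OC)c2c(c1)O[C@@H](c1ccc(OC)cc1)[C@@H]2c1cc(OC)c2c(c1)O[C@@H](c1ccc(OC)cc1OC)[C@@H]2c1cc(OC)cc(OC)c1 | intermediate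
24 | diethyl (4-methoxybenzyl)phosphonate | CCOP(=O)(Cc1ccc(OC)cc1)OCC | starting material
25 | potassium (diethoxyphosphoryl)(4-methoxyphenyl)methanide | [K+].CCOP(=O)(OCC)[CH-]c1ccc(OC)cc1 | intermediate
26 | (2R,3R)-3-[(2R,3R)-2-(2,4-dimethoxyphenyl)-3-(3,5-dimethoxyphenyl)-4-methoxy-2,3-dihydrobenzofuran-6-yl]-4-methoxy-2-(4-methoxyphenyl)-6-[(E)-4-methoxystyryl]-2,3-dihydrobenzofuran | COc1ccc(/C=C/c2cc(OC)c3c(c2)O[C@@H](c2ccc(OC)cc2)[C@@H]3c2cc(OC)c3c(c2)O[C@@H](c2ccc(OC)cc2OC)[C@@H]3c2cc(OC)cc(OC)c2)cc1 | intermediate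
27 | (2R,3R)-3-[(2R,3R)-2-(2,4-dihydroxyphenyl)-3-(3,5-dihydroxyphenyl)-4-hydroxy-2,3-dihydrobenzofuran-6-yl]-2-(4-hydroxyphenyl)-6-[(E)-4-hydroxystyryl]-2,3-dihydrobenzofuran-4-ol | Oc1ccc(/C=C/c2cc(O)c3c(c2)O[C@@H](c2ccc(O)cc2)[C@@H]3c2cc(O)c3c(c2)O[C@@H](c2ccc(O)cc2O)[C@@H]3c2cc(O)cc(O)c2)cc1 | target

Total step count: 13. Longest linear sequence: 13 steps (steps 1 to 13; iodide 6 enters a second time in step 9).

**Steps most likely to fail**

1. Step 10. The ring closure may stall because the lithium alkoxide reverts to carbanion and aldehyde on warming or attacks sulfur instead of C7a. Base may also stray to C3–H of ring system B and open that ring by β-elimination of the aryloxide. Face selectivity may be lower for a diarylmethyl carbanion than for simple alkyl cases. Fallback, from 18 to 23: the addition is run alone (LiN(iPr)2, THF, −78 °C, then 19, quench with NH4Cl at −78 °C), a known reaction type for 2-sulfinylbenzyl carbanions, and should give the hydroxy sulfoxide F1. Sulfoxide–magnesium exchange (iPrMgCl·LiCl in excess, THF), B(OMe)3 and then NaOH/H2O2 should replace the sulfinyl group by a hydroxyl group and give the phenol alcohol F2. Acid (CF3CO2H, H2O, CH2Cl2) should then ionise the 4-methoxybenzylic alcohol, the phenol closing the trans ring while the dioxolane is hydrolysed, which returns to the route at aldehyde 23.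

2. Step 5. The same displacement of the sulfinyl group from an electron-rich ring may not take place, and the face selectivity of the addition is unproven for this carbanion. Fallback, from 9 to 13: addition alone at −78 °C with 10 should give the hydroxy sulfoxide F3. Sulfoxide–magnesium exchange (iPrMgCl·LiCl in excess) followed by I2 should give the iodo alcohol F4. Intramolecular Ullmann etherification (CuI, 1,10-phenanthroline, Cs2CO3, toluene, 110 °C) should close the ring with retention at both carbons and return to 13; any C2 epimer is still corrected in step 6.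

3. Step 13. Acid may open the dihydrofuran rings to benzylic cations that are trapped by the stilbene or by the resorcinol-type rings (cationic cyclisation or oligomerisation), and cleavage of the hindered methyl ethers may be incomplete. Fallback, from 23 to 27: the methyl ethers are cleaved before the stilbene exists (BBr3, CH2Cl2), which should give the heptaphenol aldehyde F5. Silylation (tBuMe2SiCl, imidazole, DMF) should give the heptasilyl ether F6. Horner–Wadsworth–Emmons olefination with diethyl [4-(tert-butyldimethylsilyloxy)benzyl]phosphonate (NaH, THF) should give the octasilyl ether F7, and fluoride buffered with acetic acid (Bu4NF, AcOH, THF) should release the target 27 without any Lewis acid acting on the stilbene.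

**Further compounds**

F1 | step 10 | (1R,2R)-2-[(2R,3R)-2-(2,4-dimethoxyphenyl)-3-(3,5-dimethoxyphenyl)-4-methoxy-2,3-dihydrobenzofuran-6-yl]-2-{4-(1,3-dioxolan-2-yl)-2-methoxy-6-[(R)-p-tolylsulfinyl]phenyl}-1-(4-methoxyphenyl)ethanol | O[C@@H](c1ccc(OC)cc1)[C@@H](c1c(OC)cc(cc1[S@](=O)c1ccc(C)cc1)C1OCCO1)c1cc(OC)c2c(c1)O[C@@H](c1ccc(OC)cc1OC)[C@@H]2c1cc(OC)cc(OC)c1
F2 | step 10 | 2-{(1R,2R)-1-[(2R,3R)-2-(2,4-dimethoxyphenyl)-3-(3,5-dimethoxyphenyl)-4-methoxy-2,3-dihydrobenzofuran-6-yl]-2-hydroxy-2-(4-methoxyphenyl)ethyl}-5-(1,3-dioxolan-2-yl)-3-methoxyphenol | O[C@@H](c1ccc(OC)cc1)[C@@H](c1c(OC)cc(cc1O)C1OCCO1)c1cc(OC)c2c(c1)O[C@@H](c1ccc(OC)cc1OC)[C@@H]2c1cc(OC)cc(OC)c1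
F3 | step 5 | (1R,2R)-1-(2,4-dimethoxyphenyl)-2-(3,5-dimethoxyphenyl)-2-{4-(1,3-dioxolan-2-yl)-2-methoxy-6-[(R)-p-tolylsulfinyl]phenyl}ethanol | O[C@@H](c1ccc(OC)cc1OC)[C@@H](c1c(OC)cc(cc1[S@](=O)c1ccc(C)cc1)C1OCCO1)c1cc(OC)cc(OC)c1
F4 | step 5 | (1R,2R)-1-(2,4-dimethoxyphenyl)-2-(3,5-dimethoxyphenyl)-2-[4-(1,3-dioxolan-2-yl)-2-iodo-6-methoxyphenyl]ethanol | O[C@@H](c1ccc(OC)cc1OC)[C@@H](c1c(OC)cc(cc1I)C1OCCO1)c1cc(OC)cc(OC)c1
F5 | step 13 | (2R,3R)-3-[(2R,3R)-2-(2,4-dihydroxyphenyl)-3-(3,5-dihydroxyphenyl)-4-hydroxy-2,3-dihydrobenzofuran-6-yl]-4-hydroxy-2-(4-hydroxyphenyl)-2,3-dihydrobenzofuran-6-carbaldehyde | O=Cc1cc(O)c2c(c1)O[C@@H](c1ccc(O)cc1)[C@@H]2c1cc(O)c2c(c1)O[C@@H](c1ccc(O)cc1O)[C@@H]2c1cc(O)cc(O)c1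
F6 | step 13 | heptakis(tert-butyldimethylsilyl) ether of F5 | O=Cc1cc(O[Si](C)(C)C(C)(C)C)c2c(c1)O[C@@H](c1ccc(O[Si](C)(C)C(C)(C)C)cc1)[C@@H]2c1cc(O[Si](C)(C)C(C)(C)C)c2c(c1)O[C@@H](c1ccc(O[Si](C)(C)C(C)(C)C)cc1O[Si](C)(C)C(C)(C)C)[C@@H]2c1cc(O[Si](C)(C)C(C)(C)C)cc(O[Si](C)(C)C(C)(C)C)c1
F7 | step 13 | octakis(tert-butyldimethylsilyl) ether of 27 | CC(C)(C)[Si](C)(C)Oc1ccc(/C=C/c2cc(O[Si](C)(C)C(C)(C)C)c3c(c2)O[C@@H](c2ccc(O[Si](C)(C)C(C)(C)C)cc2)[C@@H]3c2cc(O[Si](C)(C)C(C)(C)C)c3c(c2)O[C@@H](c2ccc(O[Si](C)(C)C(C)(C)C)cc2O[Si](C)(C)C(C)(C)C)[C@@H]3c2cc(O[Si](C)(C)C(C)(C)C)cc(O[Si](C)(C)C(C)(C)C)c2)cc1
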